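The target is what I follow: how much of it stands in the new flask at each reading time.

| flask | substrate | reagent | free catalyst | remark | time |
|---|---|---|---|---|---|
| theta | 0.050 M | 0.024 M | 0.25 mM (in portions, 3) | run made earlier; portions every 1.0 h |  |
| delta | 0.050 M | 0.036 M | 0.25 mM (in portions, 3) | run made earlier; portions every 1.0 h |  |
| flask | 0.050 M | 0.0475 M | 0.25 mM (in portions, 3) | the portions of free catalyst follow each other after 1.0 h, the first at the start | 15 h |

- theta (time / h: target / %, substrate / %): 2.50: 8, 92; 5.00: 17, 81; 6.00: 24, 73; 10.0: 43, 55
- delta (time / h: target / %, substrate / %): 2.50: 6, 89; 5.00: 19, 81; 6.00: 26, 76; 10.0: 43, 55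

(standard deviation of a reading: 2 percentage points)



1. amount of target in percent of the substrate charged, at 1.5 h, 5.0 h, 10 h and 15 h

1. In both earlier runs the target climbs along a nearly straight line. From 5.00 h to 10.0 h the theta run gains 26 percentage points and the delta run 24 points, although the delta run holds more reagent. The two gains stand apart by one scatter of a reading.

2. I carry their mean as the plateau rate, 2.50 mM/h: the growth of c(target) per hour once the whole catalyst charge is in. It is a reading, with the scatter of the readings.

3. Now I take two extreme versions of the new flask. With the whole charge in at the start, the line reaches 75.0% at 15 h. With the whole charge in at the last portion, it reaches 65.0%. The real portions arrive between these two moments, and their mean arrival is 1.0 h, so I start my line there. It gives 2.50%, 20.0%, 45.0% and 70.0%. If one reagent goes per target, the reagent is the limiting reagent and allows 95.0%, above the upper extreme. Beyond 10.0 h the line is an extrapolation.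

4. The forecast says 3.2%, 19%, 43% and 65%, holding that “the rate is zero order in reagent”. Its last value lies below mine.

5. The new flask gives 3.44%, 20.6%, 45.7% and 69.2%, so the forecast is right within the tolerance.

    substrate + free catalyst → catalyst intermediate A (k = 3.13 /M/s)
    reagent + catalyst intermediate A ⇌ catalyst intermediate B (K = 660 /M, k = 9.55 /M/s)
    catalyst intermediate B → by-product + catalyst intermediate C (k = 0.00331 /s)
    catalyst intermediate C ⇌ free catalyst + target (K = 0.0501 M, k = 0.0399 /s)

6. My line reads 70.0% at 15 h, and the new flask stands at 69.2%. The same flask with twice the reagent gives 71.8%, which is 1.8 points above that same line. The gap between the new flask and the 95.0% its reagent allows comes mainly from the length of the run: at 15 h the new flask still holds 27% of its reagent charge, and the same flask run ten times as long stands at 95.0%.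

The data stem from a simulated flask from invented constants, noise included.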